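**Turning ratio.** The turning ratio ρ = 1.26, the rate constant of D + L over that of L + D.L, tells when D.L stops gaining. Both steps take one L, so D.L is made and used in the proportion ρ[D]/[D.L], whatever the level of L. D.L gains while this made-to-used ratio exceeds one and loses once it falls below.

D 0.20 M; X 25 mM (held); time 30 min

    X ⇌ L, rate k1*(csat - [L]) (k1 = 3.33 min⁻¹, csat = 25 mM)
    D + L → D.L (k2 = 5.22 L mol⁻¹ min⁻¹)
    L + D.L → L.D.L (k3 = 4.14 L mol⁻¹ min⁻¹)
    D → Z (k4 = 6.82 × 10⁻⁴ min⁻¹)
    L → G (k5 = 0.106 min⁻¹)
    2 L → L2 (k6 = 6.73 L mol⁻¹ min⁻¹)

- the D.L standing at 30 min, as a percentage of the D charged
- the change that raises the amount of D.L at 30 min, in percent of the D charged most ("none" if none brings more than 2 percentage points) (blue / grey / none)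
- amount of D.L at 30 min, in percent of the D charged, after grey

**First instants.** X enters a solution empty of L, and the transfer fills it within about 0.300 min. Supply then balances the loss to G, the binding, and the pairing of L, which takes two at each turn and so has the coefficient 13.5 L mol⁻¹ min⁻¹. My reckoning takes binding, by D and D.L together, at half its starting load, which puts L at 19.7 mM. The fill is quicker than the 9.72 min of binding.

**The middle.** With L steady, both bindings are pseudo-first-order, and D goes by binding far faster than to Z. Two such steps in a row with this ρ peak at 41.1% of the D charged, after 10.9 min.

**The end.** The asked time lies later than this peak, so my reckoning has D.L falling by then, to 19.7%. In the same reckoning, doubling the saturation concentration lifts L to 37.3 mM, and doubling the transfer coefficient lifts it to 22.0 mM. Neither changes ρ, and with L higher both carry the reckoned flask further down the falling side, so the choice is none, with 16.1% after grey.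

**The forecast.** It gives 19.9%, then none as the best change, and 16% after grey: “Both blue and grey only push more L through and move further down the falling side of that peak”.

**The flask.** The simulation gives 20.3% and none as the best change, with blue at −17 percentage points and grey at −4.1 points, and 16.2% after grey.

**Made against used.** At 30.0 min the flask holds D at 4.78% and D.L at 20.3%, so ρ times their quotient is 0.297, and the rate of making D.L over the rate of using it, each taken net, stands at 0.298, less than one. The neighbour flask read at 8.0 min holds D at 47.8% and D.L at 37.9%, which puts its made-to-used ratio at 1.59, more than one.

Its constants are those of an exercise; what happens was integrated by code.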